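The cyclohexadienone ring (C3a, C4, C5, C6, C7, C7a; benzofuran numbering) is a vinylogous ester: the C6 carbonyl and the enol-ether oxygen O1 on C7a stand 1,3 to each other. C7–C7a–C3a of the dihydrofuran ring is therefore treated as a masked acetone 1,3-dianion, and C4–C5–C6 as a formyl ester that already carries the quaternary, non-enolisable C5 centre. In one flask a gamma-lithiated 2-methyl-4,5-dihydrofuran-3-phosphonate (C2 and C3 preset) is acylated at C7 by the ester (C6–C7) and then closes onto the aldehyde by Horner–Wadsworth–Emmons olefination (C3a=C4). This gives the target directly and avoids a stereorandom dearomatisation at C5.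

Key step: step 9

Remark: the target is read as (2S,3S,5R), with the aryl group on C2 and the methyl group on C3 trans; atom numbers in the text are those of the benzofuran skeleton of the target.
Assumption: in step 7 the sense of induction follows the ligand antipode, and the antipode that gives the R alcohol is used.

Step 1
Reactants: 1 pent-3-yn-2-one
Product: 2 (R)-pent-3-yn-2-ol
Conditions: Ru[(R,R)-TsDPEN](p-cymene) (1 mol %), i-PrOH, rt
Reagents that add atoms: none
Why: Noyori asymmetric transfer hydrogenation of an ynone, in which the alkyne takes the place of the aryl group in the CH–π-controlled transition state so that the (R,R)-diamine complex should deliver hydride to give the R carbinol.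

Step 2
Reactants: 2 (R)-pent-3-yn-2-ol
Product: 3 (R)-pent-3-yn-2-yl methanesulfonate
Conditions: MsCl, Et3N, CH2Cl2, −78 to 0 °C
Reagents that add atoms: methanesulfonyl chloride, CS(=O)(=O)Cl
Why: Sulfonylation (mesylation) at oxygen, which leaves the C–O bond and hence the stereocentre untouched.

Step 3
Reactants: 3 (R)-pent-3-yn-2-yl methanesulfonate; 4 3,4,5-trimethoxybenzaldehyde
Product: 6 (1S,2S)-2-methyl-1-(3,4,5-trimethoxyphenyl)pent-3-yn-1-ol, via allenylindium reagent 5 (not isolated)
Conditions: Pd(dppf)Cl2 (5 mol %), InI, THF/HMPA (3:1), rt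
Reagents that add atoms: none
Why: Marshall propargylation, in which zerovalent palladium displaces the mesylate anti (SN2′), transmetalation to indium gives the axially chiral allenylindium 5, and its cyclic SE2′ addition to the aldehyde forms the C–C bond anti to the departed mesylate (2S) with the aryl group turned away from the allene methyl group (1S, anti).

Step 4
Reactants: 6 (1S,2S)-2-methyl-1-(3,4,5-trimethoxyphenyl)pent-3-yn-1-ol
Product: 7 (2S,3R)-4-iodo-3,5-dimethyl-2-(3,4,5-trimethoxyphenyl)-2,3-dihydrofuran
Conditions: I2, NaHCO3, MeCN, 0 °C, dark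
Reagents that add atoms: iodine, [I][I]
Why: 5-endo-dig iodoetherification, in which the iodonium-activated alkyne is attacked anti by the hydroxyl group at the methyl-bearing alkyne carbon to give the beta-iodo enol ether without touching either stereocentre (the 3R label is only a change of priorities).

Step 5
Reactants: 7 (2S,3R)-4-iodo-3,5-dimethyl-2-(3,4,5-trimethoxyphenyl)-2,3-dihydrofuran
Product: 8 diethyl [(4R,5S)-2,4-dimethyl-5-(3,4,5-trimethoxyphenyl)-4,5-dihydrofuran-3-yl]phosphonate
Conditions: HP(O)(OEt)2, Pd(PPh3)4 (5 mol %), Et3N, toluene, 90 °C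
Reagents that add atoms: diethyl phosphite, [H]P(=O)(OCC)OCC
Why: Hirao coupling (palladium-catalysed P–C cross-coupling of a vinyl iodide with a dialkyl phosphite), in which palladium in the vinylpalladium intermediate is trans to the ring oxygen and so cannot undergo beta-alkoxide elimination.

Step 6
Reactants: 9 dimethyl 2-methoxypropanedioate (dimethyl methoxymalonate)
Product: 11 dimethyl 2-methoxy-2-(prop-2-en-1-yl)propanedioate, via sodium enolate 10 (not isolated)
Conditions: NaH, THF, 0 °C; allyl bromide, rt
Reagents that add atoms: allyl bromide, C=CCBr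
Why: C-alkylation of a malonate enolate (SN2), which puts the allyl group on the prochiral carbon that becomes C5.

Step 7
Reactants: 11 dimethyl 2-methoxy-2-(prop-2-en-1-yl)propanedioate
Product: 13 methyl (2R)-2-(hydroxymethyl)-2-methoxypent-4-enoate, via silyl ether 12 (not isolated)
Conditions: ZnEt2 (10 mol %), chiral 2,6-bis{[2-(diarylhydroxymethyl)piperidin-1-yl]methyl}-4-methylphenol ligand (5 mol %), PhSiH3, THF, 0 °C; then 1 M HCl
Reagents that add atoms: none
Why: Enantioselective desymmetrising hydrosilylation of a prochiral malonic ester by a chiral dinuclear zinc hydride, in which the ligand pocket should tell the enantiotopic ester groups apart through the flanking methoxy and allyl groups (ligand antipode chosen for R) and the silylated product 12 should resist a second reduction.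

Step 8
Reactants: 13 methyl (2R)-2-(hydroxymethyl)-2-methoxypent-4-enoate
Product: 14 methyl (2R)-2-formyl-2-methoxypent-4-enoate
Conditions: Dess–Martin periodinane, CH2Cl2, 0 °C to rt; used at once
Reagents that add atoms: none
Why: Dess–Martin oxidation of the primary alcohol to the aldehyde, whose quaternary alpha-carbon cannot enolise, so the future C5 centre cannot be scrambled.

Step 9
Reactants: 14 methyl (2R)-2-formyl-2-methoxypent-4-enoate; 8 diethyl [(4R,5S)-2,4-dimethyl-5-(3,4,5-trimethoxyphenyl)-4,5-dihydrofuran-3-yl]phosphonate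
Product: 19 (2S,3S,5R)-5-methoxy-3-methyl-5-(prop-2-en-1-yl)-2-(3,4,5-trimethoxyphenyl)-3,5-dihydro-1-benzofuran-6(2H)-one, via lithium amino alkoxide 15 (not isolated), via lithiated phosphonate 16 (not isolated), via masked keto phosphonate 17 (not isolated), via keto phosphonate aldehyde 18 (not isolated)
Conditions: 14, LiN(Me)CH2CH2NMe2 (from the amine and n-BuLi), THF, −78 °C; added to 8 + LiN(i-Pr)2 (2.1 equiv), THF, −78 to −20 °C; then t-BuOH, −20 °C to rt; aq. NH4Cl
Reagents that add atoms: none
Why: LiN(i-Pr)2 deprotonates the C7 methyl group of 8, which is vinylogous to the phosphonate, and the allylic anion 16 is acylated at C7 by the ester of 15, whose aldehyde is masked in the flask as an amino alkoxide, so that C6–C7 forms by a vinylogous Claisen condensation that is pulled forward when the second equivalent of base deprotonates 17. tert-Butanol then traps the lithium amide with which the amino alkoxide is in equilibrium, the freed aldehyde of 18 sits next to the phosphonate-stabilised enolate, C3a adds to C4 and the oxaphosphetane collapses with loss of diethyl phosphate (intramolecular Horner–Wadsworth–Emmons reaction), which forms C3a=C4. The closest known reaction type is the gamma-acylation of beta-ketophosphonate dianions by esters followed by intramolecular Horner–Wadsworth–Emmons cyclohexenone closure, here run as one formal [3+3] annulation on the enol-ether analogue. The six-membered ring closes by 6-(enolendo)-exo-trig addition of C3a to the aldehyde and syn elimination; the carbinol and C3a centres made on the way are reversible and are destroyed in the elimination, so no new stereocentre remains and C2, C3 and the quaternary, non-enolisable C5 pass through unchanged. The step needs the ester to react before the aldehyde (secured by the amino alkoxide mask), acylation through C7 and not C3a (C3a is fully substituted) and ring closure through C3a and not C7 (which would give a four-membered ring).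

Compound list
1 | pent-3-yn-2-one | CC(=O)C#CC | starting material
2 | (R)-pent-3-yn-2-ol | C[C@@H](O)C#CC | intermediate
3 | (R)-pent-3-yn-2-yl methanesulfonate | C[C@@H](OS(C)(=O)=O)C#CC | intermediate
4 | 3,4,5-trimethoxybenzaldehyde | COc1cc(C=O)cc(OC)c1OC | starting material
5 | (aS)-iodo(methanesulfonato)(penta-2,3-dien-2-yl)indium, allenylindium reagent | CC([In](I)OS(C)(=O)=O)=[C@]=C([H])C | intermediate
6 | (1S,2S)-2-methyl-1-(3,4,5-trimethoxyphenyl)pent-3-yn-1-ol | O[C@H](c1cc(OC)c(OC)c(OC)c1)[C@H](C#CC)C | intermediate
7 | (2S,3R)-4-iodo-3,5-dimethyl-2-(3,4,5-trimethoxyphenyl)-2,3-dihydrofuran | IC1=C(C)O[C@H](c2cc(OC)c(OC)c(OC)c2)[C@H]1C | intermediate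
8 | diethyl [(4R,5S)-2,4-dimethyl-5-(3,4,5-trimethoxyphenyl)-4,5-dihydrofuran-3-yl]phosphonate | CCOP(=O)(OCC)C1=C(C)O[C@H](c2cc(OC)c(OC)c(OC)c2)[C@H]1C | intermediate
9 | dimethyl 2-methoxypropanedioate | COC(C(=O)OC)C(=O)OC | starting material
10 | sodium enolate of 9 | COC(C(=O)OC)=C([O-])OC.[Na+] | intermediate
11 | dimethyl 2-methoxy-2-(prop-2-en-1-yl)propanedioate | C=CCC(OC)(C(=O)OC)C(=O)OC | intermediate
12 | methyl (2R)-2-methoxy-2-({[methoxy(phenyl)silyl]oxy}methyl)pent-4-enoate | C=CC[C@@](OC)(CO[SiH](OC)c1ccccc1)C(=O)OC | intermediate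
13 | methyl (2R)-2-(hydroxymethyl)-2-methoxypent-4-enoate | C=CC[C@@](OC)(CO)C(=O)OC | intermediate
14 | methyl (2R)-2-formyl-2-methoxypent-4-enoate | C=CC[C@@](OC)(C=O)C(=O)OC | intermediate
15 | lithium amino alkoxide of 14: lithium (2R)-1-{[2-(dimethylamino)ethyl](methyl)amino}-2-methoxy-2-(methoxycarbonyl)pent-4-en-1-olate (both C1 epimers) | C=CC[C@@](OC)(C([O-])N(C)CCN(C)C)C(=O)OC.[Li+] | intermediate
16 | 8 lithiated at its 2-methyl group (C7 of the target) | CCOP(=O)(OCC)C1=C([CH2-])O[C@H](c2cc(OC)c(OC)c(OC)c2)[C@H]1C.[Li+] | intermediate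
17 | acylation product of 16 and 15: keto phosphonate with the aldehyde still masked as lithium amino alkoxide | CCOP(=O)(OCC)C1=C(CC(=O)[C@](CC=C)(OC)C([O-])N(C)CCN(C)C)O[C@H](c2cc(OC)c(OC)c(OC)c2)[C@H]1C.[Li+] | intermediate
18 | diethyl {(4R,5S)-2-[(3R)-3-formyl-3-methoxy-2-oxohex-5-en-1-yl]-4-methyl-5-(3,4,5-trimethoxyphenyl)-4,5-dihydrofuran-3-yl}phosphonate (present as its lithium enolate) | CCOP(=O)(OCC)C1=C(CC(=O)[C@](CC=C)(OC)C=O)O[C@H](c2cc(OC)c(OC)c(OC)c2)[C@H]1C | intermediate
19 | (2S,3S,5R)-5-methoxy-3-methyl-5-(prop-2-en-1-yl)-2-(3,4,5-trimethoxyphenyl)-3,5-dihydro-1-benzofuran-6(2H)-one | C=CC[C@@]1(OC)C=C2C(=CC1=O)O[C@H](c1cc(OC)c(OC)c(OC)c1)[C@H]2C | target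

Total step count: 9. Longest linear sequence: 6 (steps 1, 2, 3, 4, 5 and 9); the second branch is steps 6, 7, 8 and 9.

Steps most likely to fail

Step 9. The lithiated phosphonate may add to aldehyde that is not fully masked, the amino alkoxide may fragment with loss of the formyl group (retro-Claisen), or acylation by the hindered ester may be too slow to compete. The fallback makes the two bonds in separate, isolated stages. It sets out from 13 and 8. Silylation of 13 (TBSCl, imidazole, DMF) should give the silyl ether F1. Acylation of 16 (from 8 and 2.1 equiv LiN(i-Pr)2, THF, −78 to 0 °C) by F1 should give the keto phosphonate silyl ether F2. HF·pyridine in THF should give the keto phosphonate alcohol F3. Dess–Martin oxidation then gives 18, now isolated, where the route is rejoined; LiCl and DBU in MeCN (Masamune–Roush conditions) close it to 19.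

Step 7. The zinc hydride may fail to tell the two enantiotopic ester groups apart, or may reduce both. The fallback hands the differentiation to an enzyme and sets out from 11. Pig liver esterase (pH 7 phosphate buffer, pH-stat) is expected to hydrolyse one ester group to give the half-ester F4; the enantiotopic preference has to be confirmed on the first batch. Activation with i-BuOCOCl and N-methylmorpholine (THF, −15 °C) gives the mixed anhydride F5. NaBH4 reduces F5 to 13, where the route is rejoined.

Step 3. The propargylation may lose its anti selectivity with an aromatic aldehyde, and the allenyl metal may partly racemise. The fallback builds the dihydrofuran by a radical route and resolves it; it sets out from 4. Wittig ethylidenation (EtPPh3Br, KOt-Bu, THF) gives isoelemicin F6; either alkene isomer serves. Mn(OAc)3 and Cu(OAc)2 in AcOH with diethyl (2-oxopropyl)phosphonate add the phosphonate-bearing radical to the methyl-bearing alkene carbon. The benzylic cation is then trapped by the ketone oxygen trans to the methyl group. This should give 8 as a racemate together with its enantiomer F7. HPLC on a chiral stationary phase delivers 8, where the route is rejoined.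

Further compounds
F1 | step 9 | methyl (2R)-2-{[tert-butyl(dimethyl)silyl]oxymethyl}-2-methoxypent-4-enoate | C=CC[C@@](OC)(CO[Si](C)(C)C(C)(C)C)C(=O)OC
F2 | step 9 | diethyl {(4R,5S)-2-[(3R)-3-{[tert-butyl(dimethyl)silyl]oxymethyl}-3-methoxy-2-oxohex-5-en-1-yl]-4-methyl-5-(3,4,5-trimethoxyphenyl)-4,5-dihydrofuran-3-yl}phosphonate | CCOP(=O)(OCC)C1=C(CC(=O)[C@](CC=C)(OC)CO[Si](C)(C)C(C)(C)C)O[C@H](c2cc(OC)c(OC)c(OC)c2)[C@H]1C
F3 | step 9 | diethyl {(4R,5S)-2-[(3R)-3-(hydroxymethyl)-3-methoxy-2-oxohex-5-en-1-yl]-4-methyl-5-(3,4,5-trimethoxyphenyl)-4,5-dihydrofuran-3-yl}phosphonate | CCOP(=O)(OCC)C1=C(CC(=O)[C@](CC=C)(OC)CO)O[C@H](c2cc(OC)c(OC)c(OC)c2)[C@H]1C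
F4 | step 7 | (2R)-2-methoxy-2-(methoxycarbonyl)pent-4-enoic acid | C=CC[C@@](OC)(C(=O)O)C(=O)OC
F5 | step 7 | isobutyl carbonic mixed anhydride of F4 | C=CC[C@@](OC)(C(=O)OC(=O)OCC(C)C)C(=O)OC
F6 | step 3 | 1,2,3-trimethoxy-5-[(E)-prop-1-en-1-yl]benzene (isoelemicin) | C/C=C/c1cc(OC)c(OC)c(OC)c1
F7 | step 3 | diethyl [(4S,5R)-2,4-dimethyl-5-(3,4,5-trimethoxyphenyl)-4,5-dihydrofuran-3-yl]phosphonate (enantiomer of 8) | CCOP(=O)(OCC)C1=C(C)O[C@@H](c2cc(OC)c(OC)c(OC)c2)[C@@H]1C
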